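**Strategy**

The pyrrole ring of the target is cut at the C2–C3 bond. Because C2 and C3 bear no carbon substituents and C7–Br sits ortho to N1 on the benzo ring, C2 can be introduced as an isocyanide carbon on N1 and C3 as the ortho methyl group of a 2-bromo-6-methylaniline. In one operation, lithium amide deprotonation of 2-bromo-6-methylphenyl isocyanide and closure of the benzylic anion onto the isocyanide carbon forms C2–C3 and the five-membered ring, delivering 7-bromoindole with C2 and C3 free. The precursor is a benzene carrying an isocyano group flanked by bromine and methyl. A final double bromination with NBS installs C3–Br and C2–Br.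

Key step: step 3

**Route**

Step 1
Reactants: 1 2-bromo-6-methylaniline; 2 formic acid
Product: 4 N-(2-bromo-6-methylphenyl)formamide, via acetic formic anhydride 3 (not isolated)
Conditions: HCO2H, Ac2O, 55 °C, 2 h; then 1, THF, 0 °C to rt
Reagents that add atoms: formic acid, OC=O (transferred as acetic formic anhydride, CC(=O)OC=O)
Why: Mixed-anhydride N-formylation, in which the amine attacks the more electrophilic and less hindered formyl carbonyl of 3, a reagent reactive enough for a di-ortho-substituted, weakly basic aniline at or below room temperature.

Step 2
Reactants: 4 N-(2-bromo-6-methylphenyl)formamide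
Product: 5 2-bromo-6-methylphenyl isocyanide (1-bromo-2-isocyano-3-methylbenzene)
Conditions: POCl3, Et3N, CH2Cl2, 0 °C; then cold aq. Na2CO3
Reagents that add atoms: none
Why: Ugi dehydration of an N-arylformamide, in which POCl3 activates the formamide oxygen and triethylamine removes the N–H and formyl C–H protons, a net loss of water that should leave the aryl bromide and the methyl group untouched.

Step 3
Reactants: 5 2-bromo-6-methylphenyl isocyanide
Product: 9 7-bromo-1H-indole, via (3-bromo-2-isocyanobenzyl)lithium 6 (not isolated), via (7-bromo-3H-indol-2-yl)lithium 7 (not isolated), via 7-bromoindol-1-yllithium 8 (not isolated)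
Conditions: LiN(i-Pr)2 (2.1 equiv), diglyme/THF, −78 °C, then slowly to rt; H2O
Reagents that add atoms: none
Why: Lithium diisopropylamide should remove a proton from the methyl group, which the ortho isocyano group acidifies, to give the benzylic organolithium 6 at −78 °C. On warming, the carbanion adds to the terminal isocyanide carbon (an α-addition that leaves the charge on that carbon), forming the C2–C3 bond and closing the pyrrole ring in a 5-endo-dig mode, since both N1 and C2 of the N≡C unit become ring atoms, to give the imidoyllithium 7. Transfer of a C3 proton to C2, relayed by the second equivalent of amide base, aromatizes 7 to the N-lithioindole 8, which water protonates to 9. The closest known reaction type is the base-induced cyclization of ortho-tolyl isocyanides to indoles (Saegusa indole synthesis), here applied to a ring-brominated substrate. No stereocenter is formed. The step needs deprotonation at the methyl group instead of the ring C–H next to bromine, and no attack on C–Br or on the isocyanide carbon: the isocyano-activated benzylic position is by far the most acidic site, a hindered amide base does not undergo lithium–bromine exchange and adds poorly to the isocyanide, and the low temperature suppresses aryne formation.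

Step 4
Reactants: 9 7-bromo-1H-indole; 10 N-bromosuccinimide
Product: 12 2,3,7-tribromo-1H-indole, via 3,7-dibromo-1H-indole 11 (not isolated)
Conditions: NBS (2.05 equiv), THF, −78 °C to 0 °C, dark
Reagents that add atoms: N-bromosuccinimide, O=C1CCC(=O)N1Br
Why: Electrophilic aromatic bromination of the electron-rich pyrrole ring, in which the first equivalent of NBS attacks C3, the most nucleophilic position, to give 11 and the second substitutes the remaining pyrrole position C2 (directly or by attack at C3 and 1,2-shift of bromine), while the C7 bromine deactivates the benzo ring so that two equivalents at low temperature should stop at the tribromide.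

**Compound list**

1 | 2-bromo-6-methylaniline | Cc1cccc(Br)c1N | starting material
2 | formic acid | OC=O | starting material
3 | acetic formic anhydride | CC(=O)OC=O | intermediate
4 | N-(2-bromo-6-methylphenyl)formamide | O=CNc1c(C)cccc1Br | intermediate
5 | 2-bromo-6-methylphenyl isocyanide (1-bromo-2-isocyano-3-methylbenzene) | [C-]#[N+]c1c(C)cccc1Br | intermediate
6 | (3-bromo-2-isocyanobenzyl)lithium | [Li]Cc1cccc(Br)c1[N+]#[C-] | intermediate
7 | (7-bromo-3H-indol-2-yl)lithium | [Li]C1=Nc2c(Br)cccc2C1 | intermediate
8 | 7-bromoindol-1-yllithium | [Li]n1ccc2cccc(Br)c21 | intermediate
9 | 7-bromo-1H-indole | Brc1cccc2cc[nH]c12 | intermediate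
10 | N-bromosuccinimide | O=C1CCC(=O)N1Br | starting material
11 | 3,7-dibromo-1H-indole | Brc1c[nH]c2c(Br)cccc12 | intermediate
12 | 2,3,7-tribromo-1H-indole | Brc1[nH]c2c(Br)cccc2c1Br | target

Total step count: 4
Longest linear sequence: 4 steps

**Steps most likely to fail**

Risk 1, step 3 (key cyclization). Once the mixture is warmed with excess amide base, deprotonation of the ring C–H next to bromine and loss of lithium bromide (aryne formation) may compete. Addition of the amide to the isocyanide carbon or oligomerization of the isocyanide may also lower the conversion. The fallback sets out from 1 and comes back to the route at 9, building the same pyrrole ring by a Leimgruber–Batcho sequence. The amino group of 1 would be oxidized with mCPBA in hot 1,2-dichloroethane to 1-bromo-3-methyl-2-nitrobenzene F1. Its methyl group would be condensed with N,N-dimethylformamide dimethyl acetal and pyrrolidine in DMF at 110 °C to give (E)-1-[2-(3-bromo-2-nitrophenyl)ethenyl]pyrrolidine F2. Reduction of the nitro group with Fe in AcOH, which should spare the aryl bromide, lets the aniline close onto the enamine carbon and expel pyrrolidine to give 9.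

Risk 2, step 4 (double bromination). Bromination may run on into the benzo ring, or the acid- and light-sensitive N–H 2,3-dibromoindole unit may lose or shift bromine under traces of HBr during reaction and purification. The fallback sets out from 9 and comes back at 12, placing the two bromines one at a time on an N-sulfonyl indole. Compound 9 would be treated with NaH and benzenesulfonyl chloride in DMF to give 7-bromo-1-(phenylsulfonyl)-1H-indole F3. Deprotonation at C2 with lithium diisopropylamide in THF at −78 °C should give [7-bromo-1-(phenylsulfonyl)-1H-indol-2-yl]lithium F4 (not isolated), which 1,2-dibromotetrachloroethane converts into 2,7-dibromo-1-(phenylsulfonyl)-1H-indole F5. Bromination at C3 with Br2 in CH2Cl2 should give 2,3,7-tribromo-1-(phenylsulfonyl)-1H-indole F6, and cleavage of the sulfonamide with KOH in aqueous dioxane should deliver 12.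

Risk 3, step 2 (dehydration). Dehydration of the hindered formamide may stay incomplete, or the isocyanide may be hydrated back to 4 if the work-up turns acidic. The fallback sets out from 1 and comes back at 5. The amine would be converted directly into the isocyanide by the Hofmann carbylamine reaction under phase-transfer conditions (CHCl3, 50% aq. NaOH, benzyltriethylammonium chloride, CH2Cl2, reflux). This fallback makes no new compound (F0).

Further compounds
F1 | step 3 | 1-bromo-3-methyl-2-nitrobenzene | Cc1cccc(Br)c1[N+](=O)[O-]
F2 | step 3 | (E)-1-[2-(3-bromo-2-nitrophenyl)ethenyl]pyrrolidine | O=[N+]([O-])c1c(Br)cccc1/C=C/N1CCCC1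
F3 | step 4 | 7-bromo-1-(phenylsulfonyl)-1H-indole | O=S(=O)(c1ccccc1)n1ccc2cccc(Br)c21
F4 | step 4 | [7-bromo-1-(phenylsulfonyl)-1H-indol-2-yl]lithium | [Li]c1cc2cccc(Br)c2n1S(=O)(=O)c1ccccc1
F5 | step 4 | 2,7-dibromo-1-(phenylsulfonyl)-1H-indole | O=S(=O)(c1ccccc1)n1c(Br)cc2cccc(Br)c21
F6 | step 4 | 2,3,7-tribromo-1-(phenylsulfonyl)-1H-indole | O=S(=O)(c1ccccc1)n1c(Br)c(Br)c2cccc(Br)c21
F0 | step 2 | none | none
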